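**Retrosynthetic overview**

1. The acid comes from the terminal alkene of 3-allyl-1,2-dioxane 26 (ozonolysis, Pinnick). The 1,2-dioxane is the only ring that is made (the phenyl ring is bought); it is closed in step 12 by 6-exo-tet SN2 attack of the C6 hydroperoxide on a C3 mesylate, after cobalt-catalysed hydroperoxysilylation of a trisubstituted alkene (step 11).
2. The acyclic chain 19 comes from three components joined in one flask (step 7): 9-phenylnonyl pinacol boronic ester 4, the lithiated ethyl benzoate from 7, and alkenyl iodide 12. A 1,2-shift of the nonyl CH2 from boron to the carbenoid carbon makes the bond between the side-chain methine and the first CH2 of the phenylnonyl chain; a Zweifel olefination then joins that methine to the left-hand piece.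
3. Enabling feature: the side-chain methine (H, CH3 and two CH2 neighbours) lies one CH2 away from ring carbon C6, which is fully substituted (ring O1, ring CH2 C5, CH3, side-chain CH2). The methine can therefore be built as an ethylidene carbenoid inserted into a C–B bond, and C6 with its CH2 neighbour can be carried as a trisubstituted C=C, which lets boron leave by elimination and later takes up the peroxide at C6.
4. Stereocentres: side-chain methine from (−)-sparteine (step 7); C4 from (R)-3-bromo-2-methylpropan-1-ol; C3 from iridium-catalysed allylation (step 9) followed by inversion (step 12); C6 is formed without control (step 11).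

Key step: step 7

Remark on the chemistry: no known reaction type fixes the configuration of the tertiary peroxide carbon C6 in this series. Step 11 is therefore expected to give both C6 epimers, and the unwanted one is removed by chromatography after ring closure (step 12). Ring atoms are numbered O1, O2, C3–C6 as in the 1,2-dioxane of the target.

**Route**

Step 1
Reactants: 1 9-bromonon-1-ene; 2 phenylmagnesium bromide
Product: 3 non-8-en-1-ylbenzene (9-phenylnon-1-ene)
Conditions: FeCl3 (5 mol%), TMEDA, THF, 0 °C, slow addition of 2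
Reagents that add atoms: none
Why: Iron-catalysed Kumada-type cross-coupling of an aryl Grignard reagent with a primary alkyl bromide should join ring and chain without touching the remote terminal alkene.

Step 2
Reactants: 3 non-8-en-1-ylbenzene
Product: 4 4,4,5,5-tetramethyl-2-(9-phenylnonyl)-1,3,2-dioxaborolane
Conditions: pinacolborane, [Ir(cod)Cl]2 (1.5 mol%), dppm, CH2Cl2, rt
Reagents that add atoms: pinacolborane, CC1(C)OBOC1(C)C
Why: Iridium-catalysed hydroboration with pinacolborane is anti-Markovnikov for terminal alkenes and should give the linear primary boronic ester.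

Step 3
Reactants: 5 2,4,6-triisopropylbenzoic acid; 6 iodoethane
Product: 7 ethyl 2,4,6-triisopropylbenzoate
Conditions: K2CO3, DMF, rt
Reagents that add atoms: none
Why: SN2 O-alkylation of the carboxylate avoids attack at the shielded carbonyl carbon and gives the hindered benzoate that later acts as directing and leaving group.

Step 4
Reactants: 8 (R)-3-bromo-2-methylpropan-1-ol
Product: 9 (R)-(3-bromo-2-methylpropoxy)(tert-butyl)dimethylsilane
Conditions: TBSCl, imidazole, CH2Cl2, 0 °C to rt
Reagents that add atoms: tert-butyldimethylsilyl chloride, CC(C)(C)[Si](C)(C)Cl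
Why: Standard silylation of the primary alcohol; the stereocentre (the later ring carbon C4) is untouched.

Step 5
Reactants: 9 (R)-(3-bromo-2-methylpropoxy)(tert-butyl)dimethylsilane
Product: 10 (S)-tert-butyldimethyl[(2-methylpent-4-yn-1-yl)oxy]silane
Conditions: lithium acetylide–ethylenediamine complex, DMSO, 0 °C to rt
Reagents that add atoms: lithium acetylide (ethylenediamine complex), [Li]C#C
Why: SN2 displacement of the primary bromide by acetylide in a dipolar aprotic solvent; the neighbouring stereocentre is not involved and only its descriptor changes (R to S) with the priorities.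

Step 6
Reactants: 10 (S)-tert-butyldimethyl[(2-methylpent-4-yn-1-yl)oxy]silane
Product: 12 tert-butyl{[(2S,4E)-5-iodo-2,4-dimethylpent-4-en-1-yl]oxy}dimethylsilane, via alkenylalane 11 (not isolated)
Conditions: AlMe3, Cp2ZrCl2 (cat.), CH2Cl2, 0 °C to rt; then I2, THF, −30 to 0 °C
Reagents that add atoms: trimethylaluminium, C[Al](C)C; iodine, II
Why: Negishi zirconium-catalysed carboalumination adds methyl and aluminium syn across the alkyne with aluminium at the terminus, and iodinolysis with retention should give the E alkenyl iodide.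

Step 7
Reactants: 7 ethyl 2,4,6-triisopropylbenzoate; 4 4,4,5,5-tetramethyl-2-(9-phenylnonyl)-1,3,2-dioxaborolane; 12 tert-butyl{[(2S,4E)-5-iodo-2,4-dimethylpent-4-en-1-yl]oxy}dimethylsilane
Product: 19 tert-butyldimethyl{[(2S,4Z,6R)-2,4,6-trimethyl-15-phenylpentadec-4-en-1-yl]oxy}silane, via lithiated benzoate 13 (not isolated), via first boronate complex 14 (not isolated), via secondary boronic ester 15 (not isolated), via alkenyllithium 16 (not isolated), via alkenyl boronate complex 17 (not isolated), via iodo boronic ester 18 (not isolated)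
Conditions: 7, s-BuLi, (−)-sparteine, Et2O, −78 °C; 4, −78 °C then 35 °C; then 16 (from 12, t-BuLi 2 equiv, THF, −78 °C) added at −78 °C; I2, MeOH, −78 °C; NaOMe, MeOH, −78 °C to rt
Reagents that add atoms: none
Why: (−)-Sparteine-mediated deprotonation of 7 should give the configurationally stable (S)-α-oxyalkyllithium 13, which 4 borylates with retention to ate complex 14; on warming, the 9-phenylnonyl group shifts from boron to carbon anti to the departing benzoate (1,2-metallate rearrangement, inversion at carbon), which forms the bond between the chain CH2 and the methyl-bearing methine and gives (R)-boronic ester 15. Without isolation, boron then takes up alkenyllithium 16 (from 12 by lithium–iodine exchange with retention of geometry) to give ate complex 17; iodine activates its C=C bond, the secondary alkyl group migrates from boron to the alkenyl carbon with retention at the migrating methine to give 18, and methoxide-induced anti elimination of boron and iodine releases alkene 19 (Z, through the inversion of alkene geometry inherent to this sequence). The closest known reaction types are the Hoppe–Aggarwal lithiation–borylation of primary alkyl pinacol boronic esters with lithiated ethyl benzoates and the Zweifel olefination of secondary boronic esters, run here in one flask so that three components are joined around the methine carbon. No ring is closed in this step. The one new stereocentre (side-chain methine, R) is set by reagent control from (−)-sparteine and relayed by two stereospecific 1,2-shifts (inversion at the carbenoid carbon, then retention at the migrating carbon). The step needs a single homologation and migration of carbon rather than oxygen: 14 forms at −78 °C but rearranges only on warming, when surplus 13 has decomposed, the primary alkyl group migrates far faster than a pinacol oxygen, and the alkene geometry of 19 does not matter because step 11 turns either isomer into the same C6 radical.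

Step 8
Reactants: 19 tert-butyldimethyl{[(2S,4Z,6R)-2,4,6-trimethyl-15-phenylpentadec-4-en-1-yl]oxy}silane
Product: 20 (2S,4Z,6R)-2,4,6-trimethyl-15-phenylpentadec-4-en-1-ol
Conditions: TBAF, THF, 0 °C to rt
Reagents that add atoms: none
Why: Fluoride-mediated cleavage of the silyl ether frees the primary alcohol without affecting the alkene or either stereocentre.

Step 9
Reactants: 20 (2S,4Z,6R)-2,4,6-trimethyl-15-phenylpentadec-4-en-1-ol
Product: 22 (4R,5S,7Z,9R)-5,7,9-trimethyl-18-phenyloctadeca-1,7-dien-4-ol, via aldehyde 21 (not isolated)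
Conditions: allyl acetate, [Ir(cod)Cl]2 (2.5 mol%), (R)-Cl,MeO-BIPHEP (ligand antipode selected for the 4R carbinol), 4-cyano-3-nitrobenzoic acid, Cs2CO3 (20 mol%), THF, 100 °C
Reagents that add atoms: allyl acetate, C=CCOC(C)=O
Why: Krische iridium-catalysed transfer-hydrogenative carbonyl allylation from the alcohol oxidation level: aldehyde 21 is formed only transiently at the metal, so the adjacent methyl-bearing centre should not epimerise, and the chiral π-allyliridium C,O-benzoate sets the new carbinol centre as R by catalyst control.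

Step 10
Reactants: 22 (4R,5S,7Z,9R)-5,7,9-trimethyl-18-phenyloctadeca-1,7-dien-4-ol
Product: 23 (4R,5S,7Z,9R)-5,7,9-trimethyl-18-phenyloctadeca-1,7-dien-4-yl methanesulfonate
Conditions: MsCl, Et3N, CH2Cl2, 0 °C
Reagents that add atoms: methanesulfonyl chloride, CS(=O)(=O)Cl
Why: Sulfonylation of the secondary alcohol with retention turns the carbinol into the leaving group for the later SN2 ring closure.

Step 11
Reactants: 23 (4R,5S,7Z,9R)-5,7,9-trimethyl-18-phenyloctadeca-1,7-dien-4-yl methanesulfonate
Product: 24 (4R,5S,7R,9R)-5,7,9-trimethyl-18-phenyl-7-[(triethylsilyl)peroxy]octadec-1-en-4-yl methanesulfonate (formed together with its 7S epimer, which is carried along)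
Conditions: Co(thd)2 (10 mol%; thd = 2,2,6,6-tetramethylheptane-3,5-dionate), O2 (1 atm), Et3SiH, 1,2-dichloroethane, rt
Reagents that add atoms: dioxygen, O=O; triethylsilane, CC[SiH](CC)CC
Why: Mukaiyama–Isayama hydroperoxysilylation: a cobalt hydride should transfer a hydrogen atom to the less substituted carbon of the electron-rich trisubstituted alkene faster than to the terminal alkene, the tertiary C6 radical captures O2 and the peroxyl is silylated; the radical is planar and unbiased, so both C6 epimers are expected.

Step 12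
Reactants: 24 (4R,5S,7R,9R)-5,7,9-trimethyl-18-phenyl-7-[(triethylsilyl)peroxy]octadec-1-en-4-yl methanesulfonate
Product: 26 (3S,4S,6R)-4,6-dimethyl-6-[(2R)-2-methyl-11-phenylundecyl]-3-(prop-2-en-1-yl)-1,2-dioxane, via hydroperoxide 25 (not isolated)
Conditions: TBAF, THF, 0 °C; then KOt-Bu, 18-crown-6, 0 °C to rt; chromatography
Reagents that add atoms: none
Why: Fluoride unmasks the tertiary hydroperoxide, and its potassium salt should displace the secondary mesylate in a 6-exo-tet intramolecular SN2 reaction with inversion, which closes the 1,2-dioxane and sets C3 as S (3,4-cis); the C6 epimer cyclises in the same way and is removed by chromatography here.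

Step 13
Reactants: 26 (3S,4S,6R)-4,6-dimethyl-6-[(2R)-2-methyl-11-phenylundecyl]-3-(prop-2-en-1-yl)-1,2-dioxane
Product: 28 2-[(3S,4S,6R)-4,6-dimethyl-6-[(2R)-2-methyl-11-phenylundecyl]-1,2-dioxan-3-yl]acetic acid, via dioxane aldehyde 27 (not isolated)
Conditions: O3, pyridine, CH2Cl2, −78 °C; then NaClO2, NaH2PO4, 2-methylbut-2-ene, t-BuOH/H2O, 0 °C to rt
Reagents that add atoms: ozone, [O-][O+]=O; sodium chlorite, [Na+].[O-]Cl=O
Why: Ozonolysis of the terminal alkene in the presence of pyridine gives the aldehyde directly, without a reducing agent that could attack the O–O bond, and Pinnick oxidation under buffered, non-basic conditions should give the acid with the peroxide and all four stereocentres intact.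

**Compound list**

1 | 9-bromonon-1-ene | C=CCCCCCCCBr | starting material
2 | phenylmagnesium bromide | Br[Mg]c1ccccc1 | starting material
3 | non-8-en-1-ylbenzene (9-phenylnon-1-ene) | C=CCCCCCCCc1ccccc1 | intermediate
4 | 4,4,5,5-tetramethyl-2-(9-phenylnonyl)-1,3,2-dioxaborolane | CC1(C)OB(CCCCCCCCCc2ccccc2)OC1(C)C | intermediate
5 | 2,4,6-triisopropylbenzoic acid | CC(C)c1cc(C(C)C)c(C(=O)O)c(C(C)C)c1 | starting material
6 | iodoethane | CCI | starting material
7 | ethyl 2,4,6-triisopropylbenzoate | CCOC(=O)c1c(C(C)C)cc(C(C)C)cc1C(C)C | intermediate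
8 | (R)-3-bromo-2-methylpropan-1-ol | BrC[C@H](C)CO | starting material
9 | (R)-(3-bromo-2-methylpropoxy)(tert-butyl)dimethylsilane | BrC[C@H](C)CO[Si](C)(C)C(C)(C)C | intermediate
10 | (S)-tert-butyldimethyl[(2-methylpent-4-yn-1-yl)oxy]silane | C#CC[C@H](C)CO[Si](C)(C)C(C)(C)C | intermediate
11 | [(1E,4S)-5-(tert-butyldimethylsilyloxy)-2,4-dimethylpent-1-en-1-yl]dimethylalumane | C[Al](C)/C=C(C)/C[C@H](C)CO[Si](C)(C)C(C)(C)C | intermediate (not isolated)
12 | tert-butyl{[(2S,4E)-5-iodo-2,4-dimethylpent-4-en-1-yl]oxy}dimethylsilane | I/C=C(C)/C[C@H](C)CO[Si](C)(C)C(C)(C)C | intermediate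
13 | (S)-1-lithioethyl 2,4,6-triisopropylbenzoate, as its (−)-sparteine complex | [Li][C@@H](C)OC(=O)c1c(C(C)C)cc(C(C)C)cc1C(C)C | intermediate (not isolated)
14 | lithium (9-phenylnonyl)(pinacolato)[(1S)-1-(2,4,6-triisopropylbenzoyloxy)ethyl]borate | [Li+].CC1(C)O[B-](CCCCCCCCCc2ccccc2)([C@@H](C)OC(=O)c2c(C(C)C)cc(C(C)C)cc2C(C)C)OC1(C)C | intermediate (not isolated)
15 | 4,4,5,5-tetramethyl-2-[(2R)-11-phenylundecan-2-yl]-1,3,2-dioxaborolane | C[C@H](CCCCCCCCCc1ccccc1)B1OC(C)(C)C(C)(C)O1 | intermediate (not isolated)
16 | [(1E,4S)-5-(tert-butyldimethylsilyloxy)-2,4-dimethylpent-1-en-1-yl]lithium | [Li]/C=C(C)/C[C@H](C)CO[Si](C)(C)C(C)(C)C | intermediate (not isolated)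
17 | lithium [(1E,4S)-5-(tert-butyldimethylsilyloxy)-2,4-dimethylpent-1-en-1-yl](pinacolato)[(2R)-11-phenylundecan-2-yl]borate | [Li+].C[C@H](CCCCCCCCCc1ccccc1)[B-]1(/C=C(C)/C[C@H](C)CO[Si](C)(C)C(C)(C)C)OC(C)(C)C(C)(C)O1 | intermediate (not isolated)
18 | tert-butyl{[(2S,6R)-4-iodo-2,4,6-trimethyl-15-phenyl-5-(4,4,5,5-tetramethyl-1,3,2-dioxaborolan-2-yl)pentadecyl]oxy}dimethylsilane (anti adduct at C4/C5, both facial diastereomers) | C[C@H](CCCCCCCCCc1ccccc1)C(B1OC(C)(C)C(C)(C)O1)C(C)(I)C[C@H](C)CO[Si](C)(C)C(C)(C)C | intermediate (not isolated)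
19 | tert-butyldimethyl{[(2S,4Z,6R)-2,4,6-trimethyl-15-phenylpentadec-4-en-1-yl]oxy}silane | C[C@H](CCCCCCCCCc1ccccc1)/C=C(C)\C[C@H](C)CO[Si](C)(C)C(C)(C)C | intermediate
20 | (2S,4Z,6R)-2,4,6-trimethyl-15-phenylpentadec-4-en-1-ol | C[C@H](CCCCCCCCCc1ccccc1)/C=C(C)\C[C@H](C)CO | intermediate
21 | (2S,4Z,6R)-2,4,6-trimethyl-15-phenylpentadec-4-enal | C[C@H](CCCCCCCCCc1ccccc1)/C=C(C)\C[C@H](C)C=O | intermediate (not isolated)
22 | (4R,5S,7Z,9R)-5,7,9-trimethyl-18-phenyloctadeca-1,7-dien-4-ol | C[C@H](CCCCCCCCCc1ccccc1)/C=C(C)\C[C@H](C)[C@@H](CC=C)O | intermediate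
23 | (4R,5S,7Z,9R)-5,7,9-trimethyl-18-phenyloctadeca-1,7-dien-4-yl methanesulfonate | C[C@H](CCCCCCCCCc1ccccc1)/C=C(C)\C[C@H](C)[C@@H](CC=C)OS(C)(=O)=O | intermediate
24 | (4R,5S,7R,9R)-5,7,9-trimethyl-18-phenyl-7-[(triethylsilyl)peroxy]octadec-1-en-4-yl methanesulfonate | C[C@H](CCCCCCCCCc1ccccc1)C[C@@](C)(OO[Si](CC)(CC)CC)C[C@H](C)[C@@H](CC=C)OS(C)(=O)=O | intermediate
25 | (4R,5S,7R,9R)-7-hydroperoxy-5,7,9-trimethyl-18-phenyloctadec-1-en-4-yl methanesulfonate | C[C@H](CCCCCCCCCc1ccccc1)C[C@@](C)(OO)C[C@H](C)[C@@H](CC=C)OS(C)(=O)=O | intermediate (not isolated)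
26 | (3S,4S,6R)-4,6-dimethyl-6-[(2R)-2-methyl-11-phenylundecyl]-3-(prop-2-en-1-yl)-1,2-dioxane | C[C@H](CCCCCCCCCc1ccccc1)C[C@]1(C)C[C@H](C)[C@H](CC=C)OO1 | intermediate
27 | 2-[(3S,4S,6R)-4,6-dimethyl-6-[(2R)-2-methyl-11-phenylundecyl]-1,2-dioxan-3-yl]acetaldehyde | C[C@H](CCCCCCCCCc1ccccc1)C[C@]1(C)C[C@H](C)[C@H](CC=O)OO1 | intermediate (not isolated)
28 | 2-[(3S,4S,6R)-4,6-dimethyl-6-[(2R)-2-methyl-11-phenylundecyl]-1,2-dioxan-3-yl]acetic acid | C[C@H](CCCCCCCCCc1ccccc1)C[C@]1(C)C[C@H](C)[C@H](CC(=O)O)OO1 | target

**Step count and risks**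

Total steps: 13. Longest linear sequence: 10 steps (steps 4 to 13: 8, 9, 10, 12, 19, 20, 22, 23, 24, 26, 28).

Steps most likely to fail:

1. Step 7. What may go wrong: loss of enantiomeric purity of the lithiated benzoate, double homologation or an incomplete 1,2-shift in the first stage; in the second stage, slow ate-complex formation between the hindered secondary boronic ester and the β,β-disubstituted alkenyllithium in the presence of sparteine and lithium benzoate, and consumption of iodine by the diamine. Fallback (sets out from 4 and 12, returns at 19): the same bond is made by substrate-controlled Matteson homologation in isolated stages. Boronic ester 4 is cleaved with NaIO4/NH4OAc to (9-phenylnonyl)boronic acid F1 and esterified with (1S,2S)-1,2-dicyclohexylethane-1,2-diol to (4S,5S)-4,5-dicyclohexyl-2-(9-phenylnonyl)-1,3,2-dioxaborolane F2. LiCHCl2 (−100 °C) followed by ZnCl2 inserts the chloromethine carbon by 1,2-shift of the nonyl group under control of the diol, giving (4S,5S)-2-[(1R)-1-chloro-10-phenyldecyl]-4,5-dicyclohexyl-1,3,2-dioxaborolane F3. MeMgBr replaces chloride with inversion through a second 1,2-shift to give (4S,5S)-4,5-dicyclohexyl-2-[(2R)-11-phenylundecan-2-yl]-1,3,2-dioxaborolane F4. Isolated F4 is then combined with alkenyllithium 16 (from 12), I2 and NaOMe in a separate Zweifel olefination to return to 19.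

2. Step 11. What may go wrong: capture of O2 on either face of the planar C6 radical (no facial selectivity, so about half of the material is expected as the C6 epimer), and competing hydrogen-atom transfer to the terminal alkene with over-peroxidation. Fallback (sets out from 20, returns at 24): the order is changed so that the peroxide is installed while the trisubstituted alkene is the only C=C bond. Alcohol 20 is hydroperoxysilylated (Co(thd)2, O2, Et3SiH) to (2S,4R,6R)-2,4,6-trimethyl-15-phenyl-4-[(triethylsilyl)peroxy]pentadecan-1-ol F5 (with its C4 epimer) and oxidised with Dess–Martin periodinane to (2S,4R,6R)-2,4,6-trimethyl-15-phenyl-4-[(triethylsilyl)peroxy]pentadecanal F6. F6 is allylated with allylboronic acid pinacol ester under chiral phosphoric acid catalysis (TRIP, antipode selected for the 4R carbinol, −30 °C) to (4R,5S,7R,9R)-5,7,9-trimethyl-18-phenyl-7-[(triethylsilyl)peroxy]octadec-1-en-4-ol F7, which is mesylated (MsCl, Et3N) to give 24. This removes the chemoselectivity problem but not the lack of control at C6.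

3. Step 12. What may go wrong: E2 elimination of the secondary mesylate, or base-induced Kornblum–DeLaMare fragmentation of the peroxide, instead of the 6-exo-tet substitution. Fallback (sets out from 20, returns at 28): ring closure by conjugate addition instead of substitution. Alcohol 20 is oxidised (TEMPO, PhI(OAc)2) and the crude aldehyde 21 is olefinated with Ph3P=CHCO2Me to methyl (2E,4S,6Z,8R)-4,6,8-trimethyl-17-phenylheptadeca-2,6-dienoate F8. Hydroperoxysilylation (Co(thd)2, O2, Et3SiH; the enoate is inert) gives methyl (2E,4S,6R,8R)-4,6,8-trimethyl-17-phenyl-6-[(triethylsilyl)peroxy]heptadec-2-enoate F9. HCl in MeOH frees methyl (2E,4S,6R,8R)-6-hydroperoxy-4,6,8-trimethyl-17-phenylheptadec-2-enoate F10, which closes onto the enoate with Et2NH in CF3CH2OH (6-exo-trig oxa-Michael addition) to methyl 2-[(3S,4S,6R)-4,6-dimethyl-6-[(2R)-2-methyl-11-phenylundecyl]-1,2-dioxan-3-yl]acetate F11, the 3,4-cis isomer being separated from its 3,4-trans and C6 isomers. LiOH in THF/water then gives 28. In this variant C3 depends on the kinetic preference of the ring closure rather than on a stereospecific substitution, so it is held in reserve.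

Further compounds
F1 | step 7 | (9-phenylnonyl)boronic acid | OB(O)CCCCCCCCCc1ccccc1
F2 | step 7 | (4S,5S)-4,5-dicyclohexyl-2-(9-phenylnonyl)-1,3,2-dioxaborolane | c1ccccc1CCCCCCCCCB1O[C@@H](C2CCCCC2)[C@H](C2CCCCC2)O1
F3 | step 7 | (4S,5S)-2-[(1R)-1-chloro-10-phenyldecyl]-4,5-dicyclohexyl-1,3,2-dioxaborolane | Cl[C@@H](CCCCCCCCCc1ccccc1)B1O[C@@H](C2CCCCC2)[C@H](C2CCCCC2)O1
F4 | step 7 | (4S,5S)-4,5-dicyclohexyl-2-[(2R)-11-phenylundecan-2-yl]-1,3,2-dioxaborolane | C[C@H](CCCCCCCCCc1ccccc1)B1O[C@@H](C2CCCCC2)[C@H](C2CCCCC2)O1
F5 | step 11 | (2S,4R,6R)-2,4,6-trimethyl-15-phenyl-4-[(triethylsilyl)peroxy]pentadecan-1-ol | C[C@H](CCCCCCCCCc1ccccc1)C[C@@](C)(OO[Si](CC)(CC)CC)C[C@H](C)CO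
F6 | step 11 | (2S,4R,6R)-2,4,6-trimethyl-15-phenyl-4-[(triethylsilyl)peroxy]pentadecanal | C[C@H](CCCCCCCCCc1ccccc1)C[C@@](C)(OO[Si](CC)(CC)CC)C[C@H](C)C=O
F7 | step 11 | (4R,5S,7R,9R)-5,7,9-trimethyl-18-phenyl-7-[(triethylsilyl)peroxy]octadec-1-en-4-ol | C[C@H](CCCCCCCCCc1ccccc1)C[C@@](C)(OO[Si](CC)(CC)CC)C[C@H](C)[C@@H](CC=C)O
F8 | step 12 | methyl (2E,4S,6Z,8R)-4,6,8-trimethyl-17-phenylheptadeca-2,6-dienoate | C[C@H](CCCCCCCCCc1ccccc1)/C=C(C)\C[C@H](C)/C=C/C(=O)OC
F9 | step 12 | methyl (2E,4S,6R,8R)-4,6,8-trimethyl-17-phenyl-6-[(triethylsilyl)peroxy]heptadec-2-enoate | C[C@H](CCCCCCCCCc1ccccc1)C[C@@](C)(OO[Si](CC)(CC)CC)C[C@H](C)/C=C/C(=O)OC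
F10 | step 12 | methyl (2E,4S,6R,8R)-6-hydroperoxy-4,6,8-trimethyl-17-phenylheptadec-2-enoate | C[C@H](CCCCCCCCCc1ccccc1)C[C@@](C)(OO)C[C@H](C)/C=C/C(=O)OC
F11 | step 12 | methyl 2-[(3S,4S,6R)-4,6-dimethyl-6-[(2R)-2-methyl-11-phenylundecyl]-1,2-dioxan-3-yl]acetate | C[C@H](CCCCCCCCCc1ccccc1)C[C@]1(C)C[C@H](C)[C@H](CC(=O)OC)OO1
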